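**Retrosynthetic overview**
- Target 24 comes from its pentadecamethyl ether 23 by cleavage of fifteen methyl ethers. All six benzene rings (lettered A to F in the order of the target SMILES) are bought; no ring is built, only five aryl C-O bonds.
- The strategy rests on rings B and C. Each is a 4-oxy-3,5-dioxyphenyl unit whose carbon 1 (B1, C1) carries the inter-ring oxygen exactly where syringic acid carries its carboxyl carbon. The A-O-B1 and B4-O-C1 ethers are therefore the two ester links of depside 9 after loss of two CO under nickel catalysis.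
- Depside 9 is assembled from 2,4,6-trimethoxyphenol and two O-benzylsyringoyl units: acylation, debenzylation, acylation.
- The C4-O-D1 ether is ester 22 less CO. Ester 22 comes from ABC phenol 12 and DEF acid 20.
- Acid 20 comes from syringaldehyde by Chan-Lam arylation (E4-O-F1) and Dakin oxidation (formyl carbon replaced by the E1 oxygen), then Ullmann coupling with methyl 2-bromo-3,4,5-trimethoxybenzoate (D6-O-E1). Bond order: E-O-F and D-O-E in the side branch, A-O-B with B-O-C in the key step, C-O-D last.

Key step: step 6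

Remark on the chemistry: the target has no stereocentre. Compounds 1, 2, 6, 13, 14 and 18 are taken as purchased. All phenolic intermediates and the final polyphenol are handled under argon because these electron-rich rings oxidise in air.

**Route**

Step 1
Reactants: 1 syringic acid; 2 benzyl bromide
Product: 4 4-(benzyloxy)-3,5-dimethoxybenzoic acid, via dibenzylated ester 3 (not isolated)
Conditions: BnBr (2.3 equiv), K2CO3, DMF, 60 °C; then aq. NaOH, MeOH, reflux; HCl to pH 2
Reagents that add atoms: sodium hydroxide, [Na+].[OH-] (its oxygen becomes the acid OH)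
Why: Williamson alkylation of the phenoxide and the carboxylate followed by saponification of the benzyl ester should leave only the base-stable aryl benzyl ether.

Step 2
Reactants: 4 4-(benzyloxy)-3,5-dimethoxybenzoic acid
Product: 5 4-(benzyloxy)-3,5-dimethoxybenzoyl chloride
Conditions: (COCl)2, DMF (cat.), CH2Cl2, 0 °C to rt; evaporate
Reagents that add atoms: oxalyl chloride, ClC(=O)C(=O)Cl
Why: Acid chloride formation through the chloroiminium species should be clean because the carboxyl group deactivates this ring towards electrophiles and the ethers are inert.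

Step 3
Reactants: 5 4-(benzyloxy)-3,5-dimethoxybenzoyl chloride; 6 2,4,6-trimethoxyphenol
Product: 7 2,4,6-trimethoxyphenyl 4-(benzyloxy)-3,5-dimethoxybenzoate
Conditions: Et3N, DMAP (cat.), CH2Cl2, 0 °C to rt
Reagents that add atoms: none
Why: DMAP-catalysed O-acylation via the acylpyridinium ion should take the doubly ortho-substituted phenol readily, since attack at a planar acyl carbon tolerates the flanking methoxy groups.

Step 4
Reactants: 7 2,4,6-trimethoxyphenyl 4-(benzyloxy)-3,5-dimethoxybenzoate
Product: 8 2,4,6-trimethoxyphenyl 4-hydroxy-3,5-dimethoxybenzoate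
Conditions: H2 (1 atm), 10% Pd/C, EtOAc, rt
Reagents that add atoms: none
Why: Hydrogenolysis of the benzyl ether under neutral conditions should free the B4 phenol without touching the aryl ester or the methyl ethers.

Step 5
Reactants: 8 2,4,6-trimethoxyphenyl 4-hydroxy-3,5-dimethoxybenzoate; 5 4-(benzyloxy)-3,5-dimethoxybenzoyl chloride
Product: 9 2,4,6-trimethoxyphenyl 4-{[4-(benzyloxy)-3,5-dimethoxybenzoyl]oxy}-3,5-dimethoxybenzoate (triaryl depside)
Conditions: Et3N, DMAP (cat.), CH2Cl2, 0 °C to rt
Reagents that add atoms: none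
Why: A second DMAP-catalysed acylation with the acid chloride at 0 °C should be much faster than any transesterification of the existing aryl ester by the phenoxide.

Step 6
Reactants: 9 triaryl depside
Product: 11 2-{4-[4-(benzyloxy)-3,5-dimethoxyphenoxy]-3,5-dimethoxyphenoxy}-1,3,5-trimethoxybenzene (ABC benzyl ether), via monoether ester 10 (not isolated)
Conditions: Ni(cod)2 (20 mol %), 3,4-bis(dicyclohexylphosphino)thiophene (40 mol %), K3PO4 (3 equiv), mesitylene (0.02 M), 150 °C, slow argon sweep
Reagents that add atoms: none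
Why: Proposed new method: zerovalent nickel held by the cis-chelating bisphosphine should insert into each acyl C-O bond to give an acyl nickel aryloxide (divalent nickel), extrude CO by aryl migration and CO dissociation, and then form the ether by C-O reductive elimination from the aryl nickel aryloxide; the ester between rings B and C, whose aryloxide is the better leaving group, is expected to react first (10) and the trimethoxyphenyl ester second. The closest known reaction type is the decarbonylative diaryl ether synthesis from aryl esters of azine carboxylic acids with Ni(cod)2 or Pd(OAc)2 and the same thiophene-bridged bisphosphine; the electron-rich benzoyl units used here are the untested part. No ring is closed and no stereocentre is formed; the two acyclic bonds O-B1 and O-C1 are made. Reductive elimination, the slow step, should be helped because B1 and C1 have no ortho substituent while each aryloxide is flanked by two methoxy groups, which push the elimination forward and also block nickel insertion into the aryloxide's own aryl C-O bond; benzyl and methyl ethers are not cleaved without a reductant or nucleophile. The selectivity needed is that each acyl group stays paired with its own aryloxide: the chelate keeps the aryloxide on nickel, the non-polar solvent with insoluble K3PO4 offers little free phenoxide, and dilution with an argon sweep removes CO and slows bimolecular aryloxide exchange.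

Step 7
Reactants: 11 ABC benzyl ether
Product: 12 4-[2,6-dimethoxy-4-(2,4,6-trimethoxyphenoxy)phenoxy]-2,6-dimethoxyphenol (ABC phenol)
Conditions: H2 (1 atm), 10% Pd/C, EtOAc/THF, rt
Reagents that add atoms: none
Why: Benzyl ether hydrogenolysis should free the C4 phenol while diaryl ethers and methyl ethers are stable to Pd/C and hydrogen at room temperature.

Step 8
Reactants: 13 syringaldehyde; 14 3,4,5-trimethoxyphenylboronic acid
Product: 15 3,5-dimethoxy-4-(3,4,5-trimethoxyphenoxy)benzaldehyde
Conditions: Cu(OAc)2 (0.3 equiv), pyridine (5 equiv), 4 Å MS, CH2Cl2, O2 (balloon), rt; boronic acid 2 equiv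
Reagents that add atoms: none
Why: Chan-Lam oxidative O-arylation (transmetalation to a copper aryloxide, oxidation, C-O reductive elimination) tolerates doubly ortho-substituted phenols when the boronic acid is unhindered, as it is here.

Step 9
Reactants: 15 3,5-dimethoxy-4-(3,4,5-trimethoxyphenoxy)benzaldehyde
Product: 17 3,5-dimethoxy-4-(3,4,5-trimethoxyphenoxy)phenol (EF phenol), via aryl formate 16 (not isolated)
Conditions: mCPBA, CH2Cl2, 0 °C to rt; then MeOH, Et3N (cat.), rt
Reagents that add atoms: 3-chloroperoxybenzoic acid, OOC(=O)c1cccc(Cl)c1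
Why: Baeyer-Villiger (Dakin-type) oxidation should proceed with migration of the electron-rich para-oxygenated aryl group, and mild methanolysis of the formate then gives the E1 phenol.

Step 10
Reactants: 17 EF phenol; 18 methyl 2-bromo-3,4,5-trimethoxybenzoate
Product: 19 methyl 2-[3,5-dimethoxy-4-(3,4,5-trimethoxyphenoxy)phenoxy]-3,4,5-trimethoxybenzoate
Conditions: CuI (10 mol %), picolinic acid (20 mol %), K3PO4, DMSO, 100 °C, argon
Reagents that add atoms: none
Why: Ullmann-type copper-catalysed O-arylation should work because the phenol has no ortho substituent and the ortho ester group assists activation of the flanked C-Br bond.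

Step 11
Reactants: 19 DEF methyl ester
Product: 20 2-[3,5-dimethoxy-4-(3,4,5-trimethoxyphenoxy)phenoxy]-3,4,5-trimethoxybenzoic acid (DEF acid)
Conditions: LiOH·H2O, THF/MeOH/H2O, 60 °C; then 1 M HCl
Reagents that add atoms: lithium hydroxide, [Li+].[OH-] (its oxygen becomes the acid OH)
Why: Saponification of the methyl ester should proceed on warming despite the ortho aryloxy group, and aryl ethers are inert to hydroxide.

Step 12
Reactants: 20 DEF acid; 12 ABC phenol
Product: 22 4-[2,6-dimethoxy-4-(2,4,6-trimethoxyphenoxy)phenoxy]-2,6-dimethoxyphenyl 2-[3,5-dimethoxy-4-(3,4,5-trimethoxyphenoxy)phenoxy]-3,4,5-trimethoxybenzoate, via acid chloride 21 (not isolated)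
Conditions: 1-chloro-N,N,2-trimethylprop-1-en-1-amine, CH2Cl2, 0 °C to rt; then 12, Et3N, DMAP, CH2Cl2, 40 °C
Reagents that add atoms: none
Why: The neutral chloroenamine should form the acid chloride without HCl or a formylating electrophile that could attack the activated CH positions of rings E and F, and DMAP-catalysed acylation then takes the crowded C4 phenol oxygen.

Step 13
Reactants: 22 hexaaryl ester
Product: 23 pentadecamethyl ether of the target (all fifteen hydroxyls as OMe)
Conditions: Ni(cod)2 (15 mol %), 3,4-bis(dicyclohexylphosphino)thiophene (30 mol %), K3PO4 (1.5 equiv), mesitylene, 160 °C, slow argon sweep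
Reagents that add atoms: none
Why: Proposed new method: the same cycle as in step 6 (insertion of zerovalent nickel into the acyl C-O bond, CO loss, C-O reductive elimination from the aryl nickel aryloxide of divalent nickel) should form the C4-O-D1 bond; with a single ester in the molecule aryloxide exchange is degenerate, and the one ortho aryloxy group at D1 should speed CO extrusion and reductive elimination by relief of strain rather than block them. The closest known reaction type is the decarbonylative etherification of aryl azinecarboxylates with zerovalent nickel and bulky bisphosphines.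

Step 14
Reactants: 23 pentadecamethyl ether
Product: 24 CNP0175585.0 (target)
Conditions: BBr3 (45 equiv), CH2Cl2, −78 °C to rt, argon; MeOH at 0 °C, evaporate; degassed water; reverse-phase chromatography
Reagents that add atoms: none
Why: Lewis acid demethylation (boron binds each methoxy oxygen and bromide attacks the methyl carbon) should cleave all fifteen methyl ethers, while the five diaryl ether oxygens have no sp3 carbon to lose and survive.

**Compound list**
1 | syringic acid | COc1cc(C(=O)O)cc(OC)c1O | starting material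
2 | benzyl bromide | BrCc1ccccc1 | starting material
3 | benzyl 4-(benzyloxy)-3,5-dimethoxybenzoate | COc1cc(C(=O)OCc2ccccc2)cc(OC)c1OCc1ccccc1 | intermediate
4 | 4-(benzyloxy)-3,5-dimethoxybenzoic acid | COc1cc(C(=O)O)cc(OC)c1OCc1ccccc1 | intermediate
5 | 4-(benzyloxy)-3,5-dimethoxybenzoyl chloride | COc1cc(C(=O)Cl)cc(OC)c1OCc1ccccc1 | intermediate
6 | 2,4,6-trimethoxyphenol | COc1cc(OC)c(O)c(OC)c1 | starting material
7 | 2,4,6-trimethoxyphenyl 4-(benzyloxy)-3,5-dimethoxybenzoate | COc1cc(OC)c(OC(=O)c2cc(OC)c(OCc3ccccc3)c(OC)c2)c(OC)c1 | intermediate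
8 | 2,4,6-trimethoxyphenyl 4-hydroxy-3,5-dimethoxybenzoate | COc1cc(OC)c(OC(=O)c2cc(OC)c(O)c(OC)c2)c(OC)c1 | intermediate
9 | 2,4,6-trimethoxyphenyl 4-{[4-(benzyloxy)-3,5-dimethoxybenzoyl]oxy}-3,5-dimethoxybenzoate (triaryl depside) | COc1cc(OC)c(OC(=O)c2cc(OC)c(OC(=O)c3cc(OC)c(OCc4ccccc4)c(OC)c3)c(OC)c2)c(OC)c1 | intermediate
10 | 2,4,6-trimethoxyphenyl 4-[4-(benzyloxy)-3,5-dimethoxyphenoxy]-3,5-dimethoxybenzoate | COc1cc(OC)c(OC(=O)c2cc(OC)c(Oc3cc(OC)c(OCc4ccccc4)c(OC)c3)c(OC)c2)c(OC)c1 | intermediate
11 | 2-{4-[4-(benzyloxy)-3,5-dimethoxyphenoxy]-3,5-dimethoxyphenoxy}-1,3,5-trimethoxybenzene (ABC benzyl ether) | COc1cc(OC)c(Oc2cc(OC)c(Oc3cc(OC)c(OCc4ccccc4)c(OC)c3)c(OC)c2)c(OC)c1 | intermediate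
12 | 4-[2,6-dimethoxy-4-(2,4,6-trimethoxyphenoxy)phenoxy]-2,6-dimethoxyphenol (ABC phenol) | COc1cc(OC)c(Oc2cc(OC)c(Oc3cc(OC)c(O)c(OC)c3)c(OC)c2)c(OC)c1 | intermediate
13 | syringaldehyde | COc1cc(C=O)cc(OC)c1O | starting material
14 | 3,4,5-trimethoxyphenylboronic acid | COc1cc(B(O)O)cc(OC)c1OC | starting material
15 | 3,5-dimethoxy-4-(3,4,5-trimethoxyphenoxy)benzaldehyde | COc1cc(Oc2c(OC)cc(C=O)cc2OC)cc(OC)c1OC | intermediate
16 | 3,5-dimethoxy-4-(3,4,5-trimethoxyphenoxy)phenyl formate | COc1cc(Oc2c(OC)cc(OC=O)cc2OC)cc(OC)c1OC | intermediate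
17 | 3,5-dimethoxy-4-(3,4,5-trimethoxyphenoxy)phenol (EF phenol) | COc1cc(Oc2c(OC)cc(O)cc2OC)cc(OC)c1OC | intermediate
18 | methyl 2-bromo-3,4,5-trimethoxybenzoate | COC(=O)c1cc(OC)c(OC)c(OC)c1Br | starting material
19 | methyl 2-[3,5-dimethoxy-4-(3,4,5-trimethoxyphenoxy)phenoxy]-3,4,5-trimethoxybenzoate | COC(=O)c1cc(OC)c(OC)c(OC)c1Oc1cc(OC)c(Oc2cc(OC)c(OC)c(OC)c2)c(OC)c1 | intermediate
20 | 2-[3,5-dimethoxy-4-(3,4,5-trimethoxyphenoxy)phenoxy]-3,4,5-trimethoxybenzoic acid (DEF acid) | OC(=O)c1cc(OC)c(OC)c(OC)c1Oc1cc(OC)c(Oc2cc(OC)c(OC)c(OC)c2)c(OC)c1 | intermediate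
21 | 2-[3,5-dimethoxy-4-(3,4,5-trimethoxyphenoxy)phenoxy]-3,4,5-trimethoxybenzoyl chloride | ClC(=O)c1cc(OC)c(OC)c(OC)c1Oc1cc(OC)c(Oc2cc(OC)c(OC)c(OC)c2)c(OC)c1 | intermediate
22 | 4-[2,6-dimethoxy-4-(2,4,6-trimethoxyphenoxy)phenoxy]-2,6-dimethoxyphenyl 2-[3,5-dimethoxy-4-(3,4,5-trimethoxyphenoxy)phenoxy]-3,4,5-trimethoxybenzoate | COc1cc(OC)c(Oc2cc(OC)c(Oc3cc(OC)c(OC(=O)c4cc(OC)c(OC)c(OC)c4Oc4cc(OC)c(Oc5cc(OC)c(OC)c(OC)c5)c(OC)c4)c(OC)c3)c(OC)c2)c(OC)c1 | intermediate
23 | pentadecamethyl ether of the target | COc1cc(OC)c(Oc2cc(OC)c(Oc3cc(OC)c(Oc4cc(OC)c(OC)c(OC)c4Oc4cc(OC)c(Oc5cc(OC)c(OC)c(OC)c5)c(OC)c4)c(OC)c3)c(OC)c2)c(OC)c1 | intermediate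
24 | CNP0175585.0 | Oc1cc(O)c(Oc2cc(O)c(Oc3cc(O)c(Oc4cc(O)c(O)c(O)c4Oc4cc(O)c(Oc5cc(O)c(O)c(O)c5)c(O)c4)c(O)c3)c(O)c2)c(O)c1 | target

**Step count**
Total steps: 14. Longest linear sequence: 10 steps (steps 1 to 7, then 12 to 14); the DEF branch (steps 8 to 11) joins at step 12.

**Steps most likely to fail**

Step 6 (labelled). Aryloxide partners may exchange between the two ester sites before reductive elimination, which would scramble the chain into shorter and longer oligo-ethers. The aryl nickel aryloxide may also stall and be lost by protonation, and CO may bind and deactivate nickel. The fallback uses known copper-catalysed O-arylation. It sets out from 6 and returns at 11.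
- Commercial 4-bromo-2,6-dimethoxyphenol (COc1cc(Br)cc(OC)c1O) is benzylated with 2 (K2CO3, DMF) to 2-(benzyloxy)-5-bromo-1,3-dimethoxybenzene F1.
- Ullmann-type coupling of 6 with F1 (CuI, picolinic acid, K3PO4, DMSO, 100 °C) should give 2-[4-(benzyloxy)-3,5-dimethoxyphenoxy]-1,3,5-trimethoxybenzene F2. This coupling suits a crowded phenol and an aryl bromide without ortho substituents.
- Hydrogenolysis (H2, Pd/C) should give 2,6-dimethoxy-4-(2,4,6-trimethoxyphenoxy)phenol F3.
- A second coupling of F3 with F1 under the same copper conditions should give 11, which enters step 7.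

Step 13 (labelled). Insertion and CO loss at the ortho-substituted aroyl group may be slow, the ortho ether oxygen may hold nickel, and the aryl nickel species may be protonated, losing the DEF fragment. The fallback uses known chemistry and attaches ring D before rings E and F. It sets out from 12 and returns at 23.
- Rieche formylation of commercial 5-bromo-1,2,3-trimethoxybenzene (COc1cc(Br)cc(OC)c1OC; Cl2CHOMe, TiCl4, CH2Cl2, 0 °C) should give 6-bromo-2,3,4-trimethoxybenzaldehyde F4.
- Copper-catalysed O-arylation of 12 with F4 (CuI, picolinic acid, K3PO4, DMSO), helped by the ortho formyl group, should give 6-{4-[2,6-dimethoxy-4-(2,4,6-trimethoxyphenoxy)phenoxy]-2,6-dimethoxyphenoxy}-2,3,4-trimethoxybenzaldehyde F5.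
- Baeyer-Villiger oxidation (mCPBA) should pass through the corresponding 2,3,4-trimethoxyphenyl formate F6, and methanolysis should give the ABCD phenol, 6-{4-[2,6-dimethoxy-4-(2,4,6-trimethoxyphenoxy)phenoxy]-2,6-dimethoxyphenoxy}-2,3,4-trimethoxyphenol F7.
- Separately, Chan-Lam coupling of 4-bromo-2,6-dimethoxyphenol with 14 should give 5-bromo-1,3-dimethoxy-2-(3,4,5-trimethoxyphenoxy)benzene F8.
- Ullmann-type coupling of F7 with F8 (CuI, picolinic acid, K3PO4, DMSO) should give 23, which enters step 14.

Step 14. Cleavage of the fifteen methyl ethers may stop short and leave partly methylated mixtures that cannot be separated as free phenols. The pyrogallol-type rings D and F may also oxidise during aqueous isolation. The fallback replaces direct isolation by capture, purification and mild release. It sets out from 23 and returns at 24.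
- After the BBr3 treatment and methanol quench, the crude residue is acetylated in the same flask (Ac2O, pyridine, DMAP) to the pentadecaacetate of the target F9.
- F9 is air-stable and can be purified on silica; fractions that still carry methyl groups are separated and returned to BBr3.
- Deacetylation of F9 with HCl in degassed MeOH at rt under argon should give 24 after evaporation.

**Further compounds**
F1 | step 6 | 2-(benzyloxy)-5-bromo-1,3-dimethoxybenzene | COc1cc(Br)cc(OC)c1OCc1ccccc1
F2 | step 6 | 2-[4-(benzyloxy)-3,5-dimethoxyphenoxy]-1,3,5-trimethoxybenzene | COc1cc(OC)c(Oc2cc(OC)c(OCc3ccccc3)c(OC)c2)c(OC)c1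
F3 | step 6 | 2,6-dimethoxy-4-(2,4,6-trimethoxyphenoxy)phenol | COc1cc(OC)c(Oc2cc(OC)c(O)c(OC)c2)c(OC)c1
F4 | step 13 | 6-bromo-2,3,4-trimethoxybenzaldehyde | COc1cc(Br)c(C=O)c(OC)c1OC
F5 | step 13 | 6-{4-[2,6-dimethoxy-4-(2,4,6-trimethoxyphenoxy)phenoxy]-2,6-dimethoxyphenoxy}-2,3,4-trimethoxybenzaldehyde | COc1cc(OC)c(Oc2cc(OC)c(Oc3cc(OC)c(Oc4cc(OC)c(OC)c(OC)c4C=O)c(OC)c3)c(OC)c2)c(OC)c1
F6 | step 13 | 6-{4-[2,6-dimethoxy-4-(2,4,6-trimethoxyphenoxy)phenoxy]-2,6-dimethoxyphenoxy}-2,3,4-trimethoxyphenyl formate | COc1cc(OC)c(Oc2cc(OC)c(Oc3cc(OC)c(Oc4cc(OC)c(OC)c(OC)c4OC=O)c(OC)c3)c(OC)c2)c(OC)c1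
F7 | step 13 | 6-{4-[2,6-dimethoxy-4-(2,4,6-trimethoxyphenoxy)phenoxy]-2,6-dimethoxyphenoxy}-2,3,4-trimethoxyphenol | COc1cc(OC)c(Oc2cc(OC)c(Oc3cc(OC)c(Oc4cc(OC)c(OC)c(OC)c4O)c(OC)c3)c(OC)c2)c(OC)c1
F8 | step 13 | 5-bromo-1,3-dimethoxy-2-(3,4,5-trimethoxyphenoxy)benzene | COc1cc(Oc2c(OC)cc(Br)cc2OC)cc(OC)c1OC
F9 | step 14 | pentadecaacetate of the target | CC(=O)Oc1cc(OC(C)=O)c(Oc2cc(OC(C)=O)c(Oc3cc(OC(C)=O)c(Oc4cc(OC(C)=O)c(OC(C)=O)c(OC(C)=O)c4Oc4cc(OC(C)=O)c(Oc5cc(OC(C)=O)c(OC(C)=O)c(OC(C)=O)c5)c(OC(C)=O)c4)c(OC(C)=O)c3)c(OC(C)=O)c2)c(OC(C)=O)c1
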